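## Analysis of the target

The target 25 is (2R,3S,3aR,5S)-3a-allyl-5,7-dimethoxy-2-methyl-3-(3,4,5-trimethoxyphenyl)-3,3a,4,5-tetrahydro-1-benzofuran-6(2H)-one, in which the tetrahydrofuran ring B (O1, C2, C3, C3a, C7a) is fused to the six-membered ring A (C3a, C4, C5, C6, C7, C7a) and O1–C7a=C7(OMe)–C6=O is a vinylogous ester. There are four stereocentres, C2 (methyl), C3 (aryl), the quaternary C3a (allyl) and C5 (methoxy); methyl and aryl are trans on ring B, the allyl group is trans to the aryl group, and the 5-methoxy group is cis to the angular allyl group. The ring fusion holds the allyl group pseudoaxial on ring A, so the 5-methoxy group is also axial and 1,3 to it. This epimer is therefore not expected to be favoured by equilibration next to the ketone, and C5 has to be brought in with defined configuration and kept away from enolising conditions. Sensitive groups are the vinylogous ester (acid and base), the terminal alkene (no hydrogenation once it is present, limited tolerance of electrophilic oxidants) and the electron-rich arene. The difficulty lies in the quaternary C3a between the stereogenic C3 and the sp2 carbon C7a, and in a ring A that carries oxygen on four adjacent carbons. The strategy rests on the 1,3-relation of the C6 ketone and the enol ether carbon C7a across C7. This is the pattern of a β-hydroxy ketone less water, and so of a [3+2] adduct of a C6-centred N–O dipole with a C7a=C7 enol ether, in which an N–O bridge joins C6 and C7a.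

## Retrosynthetic reasoning

25 from 23. The vinylogous ester is taken back to the 7a-hydroxy ketonitrone 23. Hydrolysis of C6=N gives the ketone, and loss of water from the C7a hemiketal towards C7 gives C7=C7a. No skeletal bond is cut, and the forward step needs only weak aqueous acid.

23 from 21. The nitrone oxygen and the 7a-hydroxyl are joined again as the N–O bridge of isoxazolidine 21. Forward, a peracid oxidises nitrogen and the N-oxide opens at the ring N–O bond. The nitrogen substituent has no α-hydrogen, so the new C=N can only form at C6, which returns C6 to the ketone oxidation level.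

21 from 20 (key disconnection). The C6–C7 bond and the O–C7a bond are cut together, which opens ring A and gives nitrone 20 with the exocyclic enol ether C7a=C7. The cut is made here because it uses the 1,3-oxygen pattern directly and leaves ring B, C3a and C5 untouched. The dipole is taken at the nitrone and not at the nitrile oxide level. With a nitrile oxide, C6=N of the adduct would lie at a bridgehead of the bicyclo[3.2.1] frame formed by ring A and the N–O bridge, which is too strained to form. On this three-atom tether a nitrile oxide could only add the other way round and close a five-membered carbocycle. A saturated C6 removes that constraint. The forward reaction must bond the dipole carbon to the distal alkene carbon C7 and the oxygen to C7a.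

20 from 19, 18 and 17. The nitrone comes from aldehyde 19 by condensation with an N-alkylhydroxylamine that has no α-hydrogen. Aldehyde 19 comes from alcohol 18, and 18 from silyl ether 17. These are functional group changes that must spare the acid-sensitive enol ether and the α-alkoxy stereocentre C5.

17 from 16 and 15. The C7a=C7 bond is cut back to the lactone carbonyl of 15: a methoxymethyl carbanion equivalent adds to give lactol 16, which loses water. C7 arrives with its methoxy group, and because C3a is quaternary the dehydration can only go to the exocyclic position.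

15 from 13 and 14, and 13 from 7 and 12. The two C3a–C bonds are cut in the order allyl first, then C3a–C4. Forward, the chain is therefore put in first and allyl bromide 14 last, so that the allyl group enters the enolate face opposite the neighbouring aryl group. Triflate 12 carries C4, C5 with its methoxy group and C6 as a silyl ether, so C5 is never made on the lactone.

12 from 8. The three-carbon unit is traced to the glycerol derivative 8, whose stereocentre becomes C5. Silylation, methylation, debenzylation and triflation differentiate the two ends.

7 from 5 and 6, and 5 from 1 and 2. The C3–aryl bond is cut to butenolide 5 and aryl bromide 6. Forward, a copper-mediated conjugate addition puts the aryl group trans to the methyl group. Butenolide 5 goes back to epoxide 1, which supplies C2, and the sulfur-substituted acetic acid 2, which supplies C3, C3a and C7a and the handle for the unsaturation.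

## Alternatives that were turned down

Alternative 1: The disconnection is the C2–C3 bond of ring B on an intact aromatic ring A. Forward, diazo compound A2 would be decomposed by a chiral dirhodium tetracarboxylate, Rh2(O2CR*)4, and the metal carbene at the diarylmethyl carbon C3 would insert into the O–CH2 bond of the ortho ethoxy group to give dihydrobenzofuran A1.
- For it: both ring B stereocentres come from one catalytic step, no chiral-pool material is needed, and the arene brings the oxygens at C5, C6 and C7. Up to the stage of a complete ring B it is shorter than the chosen route.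
- Against it: A1 is aromatic, while the target needs sp3 carbons at C3a, C4 and C5. After A1 would come debenzylation, a dearomatising C-allylation at C3a in competition with O-allylation, and a selective saturation of C4=C5 beside an allyl group with control of C5. The trans relation at C2/C3 is also not assured in an insertion of this kind.
- Comparison: the chosen strategy spends more steps on ring B. In return it sets C3a by an enolate alkylation whose facial sense is fixed by the adjacent aryl group, takes C5 from the chiral pool, and needs neither a dearomatisation nor an alkene reduction.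

Alternative 2: The disconnection is the C3a–C7a bond, with ring A built from a four-carbon squaric unit and an alkenyl chain. Forward, cyclobutenone A4 would open thermally (4π) to a dienylketene, and its ketene carbon (the later C7a) would close (6π) onto the disubstituted alkene terminus (the later C3a) to give dienone A3.
- For it: it is convergent and reagent-free, and ring A and the quaternary carbon form in one step with all ring oxygens already in place. On convergence it is stronger than the chosen route.
- Against it: the configuration of C3a is decided in a pericyclic closure steered only by the alkene geometry and by the C3 centre of an open chain. A3 has three methoxy groups and its carbonyl at the carbon that must become C7a, so after desilylation and ring B closure the C6 enol ether must become the ketone and C4=C5 must be reduced with control of C5. Linearly conjugated cyclohexadienones of this type also tend to dimerise.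
- Comparison: the chosen route is linear, but the oxidation pattern of ring A is correct as soon as the adduct is unmasked, and C3a and C5 are fixed before ring A exists.

Alternative 3: The disconnection is the O1–C7a bond. Forward, the C2 hydroxyl of the prochiral dienone A6 would add in a 5-exo-trig oxa-Michael reaction to one of the two diastereotopic enone β-carbons to give A5, which closes ring B and makes C3a stereogenic.
- For it: it is the shortest plan, it uses the symmetry of the dienone, and a single ring closure delivers ring B and C3a. In step economy it is clearly better than the chosen route.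
- Against it: A5 is a double-bond isomer of the target, unsaturated at C4=C5 and saturated at C7–C7a. Correction needs a dehydrogenation across C7–C7a and a conjugate reduction of C4=C5 with control of C5, in the presence of the allyl group. The oxa-Michael addition is reversible, so the choice between the two arms, and with it C3a, rests on a modest thermodynamic bias. A6 also needs a quaternary carbon bearing a secondary benzylic chain, which is hard to reach by phenol dearomatisation.
- Comparison: the chosen route sets C3a kinetically by alkylation, and after unmasking it has the C7=C7a and C4–C5 oxidation states in place, so no late redox adjustment of ring A is needed.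

Key step: step 15

Remark on the chemistry: the dipole is used as the N-tert-butyl nitrone; enol ether 17 is assumed to form mainly as the Z isomer (7-OMe syn to O1), and the E isomer is expected to react in the same sense but more slowly.

## Route

Step 1
Reactants: 1 (R)-propylene oxide; 2 (phenylsulfanyl)acetic acid
Product: 3 (5R)-5-methyl-3-(phenylsulfanyl)dihydrofuran-2(3H)-one (C3 epimers)
Conditions: 2, LDA (2.1 equiv), THF, 0 °C; then 1, 0 °C→rt; 1 M HCl; TsOH (cat.), PhH, reflux
Reagents that add atoms: none
Why: The dianion of 2 opens the epoxide at the unsubstituted carbon (SN2), so the stereocentre of 1 is untouched and becomes C2 of the target; the γ-hydroxy acid lactonises on acidification.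

Step 2
Reactants: 3 (5R)-5-methyl-3-(phenylsulfanyl)dihydrofuran-2(3H)-one
Product: 5 (R)-5-methylfuran-2(5H)-one, via sulfoxide 4 (not isolated)
Conditions: mCPBA (1.0 equiv), CH2Cl2, −78 °C; then CaCO3, PhMe, 110 °C
Reagents that add atoms: none
Why: Sulfide oxidation followed by thermal syn-elimination of the sulfoxide should give the butenolide; the γ-stereocentre is not involved and no base is present that could enolise it.

Step 3
Reactants: 5 (R)-5-methylfuran-2(5H)-one; 6 5-bromo-1,2,3-trimethoxybenzene
Product: 7 (4R,5R)-5-methyl-4-(3,4,5-trimethoxyphenyl)dihydrofuran-2(3H)-one (trans)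
Conditions: 6, Mg, THF (Grignard reagent, 1.5 equiv); CuBr·SMe2 (10 mol%), THF, −40 °C; then 5; 1 M HCl
Reagents that add atoms: none
Why: Copper-catalysed conjugate addition of the aryl Grignard reagent; the aryl group should add to the butenolide face opposite the C5 methyl group, which sets C3 of the target trans to C2.

Step 4
Reactants: 8 (R)-3-(benzyloxy)propane-1,2-diol
Product: 9 (S)-1-(benzyloxy)-3-[(tert-butyldiphenylsilyl)oxy]propan-2-ol
Conditions: TBDPSCl (1.05 equiv), imidazole, CH2Cl2, 0 °C
Reagents that add atoms: tert-butyl(chloro)diphenylsilane (TBDPSCl), CC(C)(C)[Si](Cl)(c1ccccc1)c1ccccc1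
Why: The bulky silyl chloride should react selectively at the primary hydroxyl; the stereocentre is untouched (the descriptor changes only because the priorities change).

Step 5
Reactants: 9 (S)-1-(benzyloxy)-3-[(tert-butyldiphenylsilyl)oxy]propan-2-ol
Product: 10 (S)-[3-(benzyloxy)-2-methoxypropoxy](tert-butyl)diphenylsilane
Conditions: Me3OBF4, 1,8-bis(dimethylamino)naphthalene, CH2Cl2, rt
Reagents that add atoms: trimethyloxonium tetrafluoroborate, C[O+](C)C.F[B-](F)(F)F
Why: O-Methylation without an alkoxide avoids migration of the neighbouring silyl group; this methoxy group becomes the 5-OMe of the target.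

Step 6
Reactants: 10 (S)-[3-(benzyloxy)-2-methoxypropoxy](tert-butyl)diphenylsilane
Product: 11 (S)-3-[(tert-butyldiphenylsilyl)oxy]-2-methoxypropan-1-ol
Conditions: H2 (1 atm), Pd/C, EtOAc, rt
Reagents that add atoms: none
Why: Hydrogenolysis of the benzyl ether frees the primary alcohol; the silyl ether and the methyl ether are inert, and no alkene is present yet.

Step 7
Reactants: 11 (S)-3-[(tert-butyldiphenylsilyl)oxy]-2-methoxypropan-1-ol
Product: 12 (R)-3-[(tert-butyldiphenylsilyl)oxy]-2-methoxypropyl trifluoromethanesulfonate
Conditions: Tf2O, 2,6-lutidine, CH2Cl2, −78 °C; used at once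
Reagents that add atoms: trifluoromethanesulfonic anhydride, O=S(=O)(OS(=O)(=O)C(F)(F)F)C(F)(F)F
Why: A β-alkoxy primary electrophile alkylates lactone enolates reliably only as the triflate; the stereocentre is not touched.

Step 8
Reactants: 7 (4R,5R)-5-methyl-4-(3,4,5-trimethoxyphenyl)dihydrofuran-2(3H)-one; 12 (R)-3-[(tert-butyldiphenylsilyl)oxy]-2-methoxypropyl trifluoromethanesulfonate
Product: 13 (3S,4R,5R)-3-[(2S)-3-[(tert-butyldiphenylsilyl)oxy]-2-methoxypropyl]-5-methyl-4-(3,4,5-trimethoxyphenyl)dihydrofuran-2(3H)-one (3,4-trans expected as the main isomer)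
Conditions: LDA (1.05 equiv), THF, −78 °C; then 12, DMPU, −78→−40 °C
Reagents that add atoms: none
Why: Lithium enolate alkylation (SN2 at the primary triflate) forms the C3a–C4 bond and brings in C5 with its configuration from 8; the configuration of the new α-centre is of no consequence because it is enolised again in step 9.

Step 9
Reactants: 13 α-monoalkylated lactone; 14 allyl bromide
Product: 15 (3R,4S,5R)-3-allyl-3-[(2S)-3-[(tert-butyldiphenylsilyl)oxy]-2-methoxypropyl]-5-methyl-4-(3,4,5-trimethoxyphenyl)dihydrofuran-2(3H)-one
Conditions: LDA (1.2 equiv), THF/DMPU, −78 °C; then 14, −78→−30 °C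
Reagents that add atoms: none
Why: Alkylation of the trisubstituted lactone enolate; allyl bromide should enter the face opposite the adjacent aryl group, which places the allyl group trans to aryl and sets the quaternary C3a.

Step 10
Reactants: 15 quaternary lactone
Product: 16 lactol (2-(methoxymethyl)tetrahydrofuran-2-ol from 15; anomers, in equilibrium with the open γ-hydroxy ketone)
Conditions: Bu3SnCH2OMe, n-BuLi, THF, −78 °C; then 15, −78 °C; H2O
Reagents that add atoms: tributyl(methoxymethyl)stannane, CCCC[Sn](CCCC)(CCCC)COC
Why: Tin–lithium exchange gives methoxymethyllithium, which adds once to the hindered lactone carbonyl because the lithium hemiketal persists at low temperature; this brings in C7 with its methoxy group.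

Step 11
Reactants: 16 lactol
Product: 17 (2Z,3R,4S,5R)-3-allyl-3-[(2S)-3-[(tert-butyldiphenylsilyl)oxy]-2-methoxypropyl]-2-(methoxymethylene)-5-methyl-4-(3,4,5-trimethoxyphenyl)tetrahydrofuran
Conditions: PPTS (5 mol%), PhH, reflux, 4 Å MS; then Et3N
Reagents that add atoms: none
Why: Acid-catalysed dehydration through the C7a oxocarbenium ion; only C7 carries a hydrogen (C3a is quaternary), so the exocyclic enol ether is the only alkene that can form, and the reversible conditions should favour the Z isomer with the methoxy group away from C3a.

Step 12
Reactants: 17 silyl-protected enol ether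
Product: 18 (2S)-3-[(2Z,3R,4S,5R)-3-allyl-2-(methoxymethylene)-5-methyl-4-(3,4,5-trimethoxyphenyl)tetrahydrofuran-3-yl]-2-methoxypropan-1-ol
Conditions: TBAF, THF, 0 °C→rt
Reagents that add atoms: none
Why: Fluoride cleaves the silyl ether under basic conditions that leave the enol ether intact; the alcohol is freed only now, when no lactone is left that it could attack.

Step 13
Reactants: 18 primary alcohol
Product: 19 (2S)-3-[(2Z,3R,4S,5R)-3-allyl-2-(methoxymethylene)-5-methyl-4-(3,4,5-trimethoxyphenyl)tetrahydrofuran-3-yl]-2-methoxypropanal
Conditions: DMP (1,1,1-triacetoxy-1,2-benziodoxol-3(1H)-one), pyridine, CH2Cl2, 0 °C→rt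
Reagents that add atoms: none
Why: Periodinane oxidation of the primary alcohol buffered with pyridine should spare the enol ether and not epimerise the α-alkoxy aldehyde.

Step 14
Reactants: 19 α-methoxy aldehyde
Product: 20 (Z)-N-tert-butyl nitrone of 19 (C6=N(O)t-Bu)
Conditions: t-BuNHOH·HCl, NaHCO3, MgSO4, CH2Cl2, rt
Reagents that add atoms: N-tert-butylhydroxylamine hydrochloride, CC(C)(C)NO.Cl
Why: Condensation of the aldehyde with the N-alkylhydroxylamine gives the Z-aldonitrone under buffered conditions that protect the enol ether and C5; the tert-butyl group is chosen because it has no α-hydrogen (needed in step 16).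

Step 15
Reactants: 20 N-tert-butyl nitrone
Product: 21 bridged N-tert-butyl isoxazolidine (6-oxa-7-azabicyclo[3.2.1]octane core: N on C6 and O on C7a on the ring A face syn to C3; 7-OMe syn to the N–O bridge; 3a-allyl and 5-OMe on the other face; ring B intact)
Conditions: PhMe (0.02 M), 100–110 °C, sealed tube
Reagents that add atoms: none
Why: On heating, the Z-nitrone reaches the exocyclic enol ether from the face of ring B that carries C4, the only face the three-atom tether C5–C4–C3a allows, and a concerted, suprafacial [3+2] cycloaddition forms the C6–C7 and O–C7a bonds. The closest known reaction types are the intramolecular nitrone–alkene cycloaddition in its bridged mode and the addition of nitrones to exocyclic enol ethers such as 2-alkylidene tetrahydrofurans, in which the oxygen ends on the acetal carbon. Ring A closes as a six-membered carbocycle by bonding at the distal alkene carbon C7 (6-endo with respect to C7a=C7), and the isoxazolidine is the five-membered ring of the cycloaddition. The bicyclic core is saturated at the bridgehead C6 and so avoids the strain that a C6=N bond would bring. Of the new centres, C7a is set by the tether (oxygen syn to C4), C6 is tied to C7a through the N–O bridge, and C7 follows from the enol ether geometry (Z puts 7-OMe syn to the bridge); all three are removed again in steps 16 and 17, so their sense does not matter, and C5 is not involved. The selectivity needed is regiochemical, bridged (C6 to C7) against fused (C6 to C7a, five-membered carbocycle). Both alkene carbons carry oxygen, so little electronic bias is expected, and the bridged mode should be secured sterically: C7a is fully substituted and flanked by the quaternary C3a, so that C–C bonding there would create two adjacent fully substituted carbons, whereas the small oxygen terminus can bond to C7a. At or below 110 °C the [3,3] shift of the 1,5-diene C7=C7a–C3a–CH2–CH=CH2 should stay slow.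

Step 16
Reactants: 21 bridged N-tert-butyl isoxazolidine
Product: 23 7a-hydroxy N-tert-butyl C6-ketonitrone (cyclic hemiketal at C7a), via isoxazolidine N-oxide 22 (not isolated)
Conditions: mCPBA (1.05 equiv), NaHCO3, CH2Cl2, −20→0 °C
Reagents that add atoms: 3-chloroperoxybenzoic acid (mCPBA), OOC(=O)c1cccc(Cl)c1
Why: Peracid oxidation of an N-alkyl isoxazolidine gives the N-oxide, which opens at the ring N–O bond with loss of an α-hydrogen to a β-hydroxy nitrone; the tert-butyl group has no α-hydrogen, so the C=N can only form at C6, which is no longer a bridgehead once the bridge is cut. N-Oxidation should be faster than epoxidation of the monosubstituted alkene at this temperature.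

Step 17
Reactants: 23 7a-hydroxy ketonitrone
Product: 25 (2R,3S,3aR,5S)-3a-allyl-5,7-dimethoxy-2-methyl-3-(3,4,5-trimethoxyphenyl)-3,3a,4,5-tetrahydro-1-benzofuran-6(2H)-one, via 7a-hydroxy ketone 24 (not isolated)
Conditions: 0.5 M aq. oxalic acid, THF, rt; then PPTS (cat.), PhH, 4 Å MS, rt
Reagents that add atoms: water, O
Why: Mild acid hydrolysis of the ketonitrone frees the C6 ketone, and the C7a hemiketal then loses water towards C7 (β-hydroxy ketone dehydration) to give the vinylogous ester. C5 should not enolise under these weakly acidic conditions, so its configuration from 8 is kept.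

## Compound list

1 | (R)-propylene oxide | C[C@@H]1CO1 | starting material
2 | (phenylsulfanyl)acetic acid | OC(=O)CSc1ccccc1 | starting material
3 | (5R)-5-methyl-3-(phenylsulfanyl)dihydrofuran-2(3H)-one (C3 epimers) | C[C@@H]1CC(Sc2ccccc2)C(=O)O1 | intermediate
4 | (5R)-5-methyl-3-(phenylsulfinyl)dihydrofuran-2(3H)-one (not isolated) | C[C@@H]1CC(S(=O)c2ccccc2)C(=O)O1 | intermediate
5 | (R)-5-methylfuran-2(5H)-one | C[C@@H]1C=CC(=O)O1 | intermediate
6 | 5-bromo-1,2,3-trimethoxybenzene | COc1cc(Br)cc(OC)c1OC | starting material
7 | (4R,5R)-5-methyl-4-(3,4,5-trimethoxyphenyl)dihydrofuran-2(3H)-one | O=C1C[C@H](c2cc(OC)c(OC)c(OC)c2)[C@@H](C)O1 | intermediate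
8 | (R)-3-(benzyloxy)propane-1,2-diol | OC[C@@H](O)COCc1ccccc1 | starting material
9 | (S)-1-(benzyloxy)-3-[(tert-butyldiphenylsilyl)oxy]propan-2-ol | CC(C)(C)[Si](c1ccccc1)(c1ccccc1)OC[C@@H](O)COCc1ccccc1 | intermediate
10 | (S)-[3-(benzyloxy)-2-methoxypropoxy](tert-butyl)diphenylsilane | CC(C)(C)[Si](c1ccccc1)(c1ccccc1)OC[C@@H](OC)COCc1ccccc1 | intermediate
11 | (S)-3-[(tert-butyldiphenylsilyl)oxy]-2-methoxypropan-1-ol | CC(C)(C)[Si](c1ccccc1)(c1ccccc1)OC[C@@H](OC)CO | intermediate
12 | (R)-3-[(tert-butyldiphenylsilyl)oxy]-2-methoxypropyl trifluoromethanesulfonate | CC(C)(C)[Si](c1ccccc1)(c1ccccc1)OC[C@@H](OC)COS(=O)(=O)C(F)(F)F | intermediate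
13 | (3S,4R,5R)-3-[(2S)-3-[(tert-butyldiphenylsilyl)oxy]-2-methoxypropyl]-5-methyl-4-(3,4,5-trimethoxyphenyl)dihydrofuran-2(3H)-one (main isomer drawn) | CC(C)(C)[Si](c1ccccc1)(c1ccccc1)OC[C@@H](OC)C[C@@H]1C(=O)O[C@H](C)[C@H]1c1cc(OC)c(OC)c(OC)c1 | intermediate
14 | allyl bromide | C=CCBr | starting material
15 | (3R,4S,5R)-3-allyl-3-[(2S)-3-[(tert-butyldiphenylsilyl)oxy]-2-methoxypropyl]-5-methyl-4-(3,4,5-trimethoxyphenyl)dihydrofuran-2(3H)-one | C=CC[C@]1(C[C@H](OC)CO[Si](c2ccccc2)(c2ccccc2)C(C)(C)C)C(=O)O[C@H](C)[C@H]1c1cc(OC)c(OC)c(OC)c1 | intermediate
16 | lactol: 2-(methoxymethyl)tetrahydrofuran-2-ol from 15 (anomers) | C=CC[C@]1(C[C@H](OC)CO[Si](c2ccccc2)(c2ccccc2)C(C)(C)C)C(O)(COC)O[C@H](C)[C@H]1c1cc(OC)c(OC)c(OC)c1 | intermediate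
17 | (2Z,3R,4S,5R)-3-allyl-3-[(2S)-3-[(tert-butyldiphenylsilyl)oxy]-2-methoxypropyl]-2-(methoxymethylene)-5-methyl-4-(3,4,5-trimethoxyphenyl)tetrahydrofuran | C=CC[C@]1(C[C@H](OC)CO[Si](c2ccccc2)(c2ccccc2)C(C)(C)C)/C(=C/OC)O[C@H](C)[C@H]1c1cc(OC)c(OC)c(OC)c1 | intermediate
18 | (2S)-3-[(2Z,3R,4S,5R)-3-allyl-2-(methoxymethylene)-5-methyl-4-(3,4,5-trimethoxyphenyl)tetrahydrofuran-3-yl]-2-methoxypropan-1-ol | C=CC[C@]1(C[C@H](OC)CO)/C(=C/OC)O[C@H](C)[C@H]1c1cc(OC)c(OC)c(OC)c1 | intermediate
19 | (2S)-3-[(2Z,3R,4S,5R)-3-allyl-2-(methoxymethylene)-5-methyl-4-(3,4,5-trimethoxyphenyl)tetrahydrofuran-3-yl]-2-methoxypropanal | C=CC[C@]1(C[C@H](OC)C=O)/C(=C/OC)O[C@H](C)[C@H]1c1cc(OC)c(OC)c(OC)c1 | intermediate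
20 | (Z)-N-tert-butyl nitrone of 19 | C=CC[C@]1(C[C@H](OC)/C=[N+](\[O-])C(C)(C)C)/C(=C/OC)O[C@H](C)[C@H]1c1cc(OC)c(OC)c(OC)c1 | intermediate
21 | bridged N-tert-butyl isoxazolidine (N on C6, O on C7a, 7-OMe syn to the bridge) | C=CC[C@]12C[C@H](OC)[C@H]3N(C(C)(C)C)O[C@@]1([C@@H]3OC)O[C@H](C)[C@H]2c1cc(OC)c(OC)c(OC)c1 | intermediate
22 | N-oxide of 21 (not isolated) | C=CC[C@]12C[C@H](OC)[C@H]3[N+]([O-])(C(C)(C)C)O[C@@]1([C@@H]3OC)O[C@H](C)[C@H]2c1cc(OC)c(OC)c(OC)c1 | intermediate
23 | 7a-hydroxy N-tert-butyl C6-ketonitrone (hemiketal) | C=CC[C@]12C[C@H](OC)C(=[N+]([O-])C(C)(C)C)[C@@H](OC)[C@]1(O)O[C@H](C)[C@H]2c1cc(OC)c(OC)c(OC)c1 | intermediate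
24 | 7a-hydroxy ketone (hemiketal, not isolated) | C=CC[C@]12C[C@H](OC)C(=O)[C@@H](OC)[C@]1(O)O[C@H](C)[C@H]2c1cc(OC)c(OC)c(OC)c1 | intermediate
25 | (2R,3S,3aR,5S)-3a-allyl-5,7-dimethoxy-2-methyl-3-(3,4,5-trimethoxyphenyl)-3,3a,4,5-tetrahydro-1-benzofuran-6(2H)-one | C=CC[C@]12C[C@H](OC)C(=O)C(OC)=C1O[C@H](C)[C@H]2c1cc(OC)c(OC)c(OC)c1 | target

## Step count and least certain steps

Total step count: 17. Longest linear sequence: 14 steps (steps 4–17, from 8 through triflate 12). Steps 1–3 are a three-step branch from 1 that supplies lactone 7 and joins at step 8.

Step 15 (key step). The most likely failure is closure in the fused sense, with C6 bonding to C7a and a five-membered carbocycle forming, because that geometry suits a three-atom tether best. A second risk is no reaction at a temperature the substrate tolerates; the E enol ether isomer, which would place the 7-methoxy group axial, may lag behind. The fallback sets out from aldehyde 19 and closes the same C6–C7 bond by an aldol-type reaction. A mild Lewis acid (MgBr2·OEt2 or Me2AlCl, CH2Cl2, −78 °C) should make the enol ether add through C7 to the aldehyde carbon, and loss of the C7 proton from the C7a oxocarbenium ion should give the 6-hydroxy enol ether F1. Oxidation of this allylic alcohol with DMP and pyridine (or MnO2) returns to the route at 25.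

Step 16. Several things can go wrong: N-oxidation of the hindered nitrogen may be slow enough for epoxidation of the allyl group to compete, isobutene may be lost from the N-oxide instead of ring opening, the ring-opened intermediate may fragment at the C7–C7a bond instead of losing the C6 hydrogen, and the first-formed nitrone may be oxidised further. The fallback sets out from 21. Zn in AcOH should cleave the N–O bond reductively to the N-tert-butylamino hemiketal F2. Oxidation of this secondary amine with H2O2 and catalytic Na2WO4 in MeOH, again regiospecific because the tert-butyl group has no α-hydrogen, returns to the route at 23.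

Step 9. The risk is poor facial selectivity in the quaternisation, because the methyl group on the next carbon lies on the face the electrophile must use, or incomplete enolisation of the hindered lactone. The fallback sets out from 13. The enolate (LiHMDS) is trapped on oxygen with allyl chloroformate to give the allyl enol carbonate F3. A palladium-catalysed decarboxylative allylation (Pd2(dba)3 with a chiral phosphinooxazoline ligand chosen to reinforce the substrate bias) then returns to the route at 15.

Step 11. The dehydration is reversible, so conversion may be incomplete, and the exocyclic enol ether may be lost again to acid-catalysed addition on work-up. The fallback sets out from 16. The lactol is converted with MeOH and PPTS into the mixed methyl ketal F4, and methanol is then eliminated irreversibly in a basic medium with TMSOTf and i-Pr2NEt (CH2Cl2, −78→0 °C), which returns to the route at 17.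

Step 17. Hydrolysis of the hindered nitrone may be slow, and prolonged contact with acid could epimerise C5 through the enol or the N-hydroxy enamine. The fallback sets out from 23. Buffered TiCl3 (NH4OAc, THF/H2O, 0 °C) should deoxygenate the nitrone to the N-tert-butyl imine F5, which hydrolyses quickly in the same buffer to 24; the dehydration then returns to the route at 25.

## Further compounds

F1 | step 15 | 6-hydroxy enol ether: (2R,3S,3aR,5S)-3a-allyl-5,7-dimethoxy-2-methyl-3-(3,4,5-trimethoxyphenyl)-2,3,3a,4,5,6-hexahydro-1-benzofuran-6-ol (C6 epimers) | C=CC[C@]12C[C@H](OC)C(O)C(OC)=C1O[C@H](C)[C@H]2c1cc(OC)c(OC)c(OC)c1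
F2 | step 16 | 6-(tert-butylamino) 7a-hydroxy hemiketal from reductive N–O cleavage of 21 | C=CC[C@]12C[C@H](OC)[C@@H](NC(C)(C)C)[C@@H](OC)[C@]1(O)O[C@H](C)[C@H]2c1cc(OC)c(OC)c(OC)c1
F3 | step 9 | allyl enol carbonate of 13 | C=CCOC(=O)OC1=C(C[C@H](OC)CO[Si](c2ccccc2)(c2ccccc2)C(C)(C)C)[C@H](c2cc(OC)c(OC)c(OC)c2)[C@@H](C)O1
F4 | step 11 | mixed methyl ketal of 16 (anomers) | C=CC[C@]1(C[C@H](OC)CO[Si](c2ccccc2)(c2ccccc2)C(C)(C)C)C(OC)(COC)O[C@H](C)[C@H]1c1cc(OC)c(OC)c(OC)c1
F5 | step 17 | 7a-hydroxy N-tert-butyl C6-ketimine | C=CC[C@]12C[C@H](OC)C(=NC(C)(C)C)[C@@H](OC)[C@]1(O)O[C@H](C)[C@H]2c1cc(OC)c(OC)c(OC)c1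
A1 | alternative 1 | trans-6-(benzyloxy)-5,7-dimethoxy-2-methyl-3-(3,4,5-trimethoxyphenyl)-2,3-dihydrobenzofuran | c12cc(OC)c(OCc3ccccc3)c(OC)c1O[C@H](C)[C@H]2c1cc(OC)c(OC)c(OC)c1
A2 | alternative 1 | [4-(benzyloxy)-2-ethoxy-3,5-dimethoxyphenyl](3,4,5-trimethoxyphenyl)diazomethane | CCOc1c(OC)c(OCc2ccccc2)c(OC)cc1C(=[N+]=[N-])c1cc(OC)c(OC)c(OC)c1
A3 | alternative 2 | 6-allyl-2,3,4-trimethoxy-6-[(1S,2R)-2-(tert-butyldimethylsilyloxy)-1-(3,4,5-trimethoxyphenyl)propyl]cyclohexa-2,4-dienone | C=CC[C@@]1(C=C(OC)C(OC)=C(OC)C1=O)[C@H](c1cc(OC)c(OC)c(OC)c1)[C@@H](C)O[Si](C)(C)C(C)(C)C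
A4 | alternative 2 | 4-alkenyl-2,3,4-trimethoxycyclobut-2-en-1-one precursor of A3 (C4 epimers; alkene geometry left open) | COC1=C(OC)C(OC)(C=C(CC=C)[C@H](c2cc(OC)c(OC)c(OC)c2)[C@@H](C)O[Si](C)(C)C(C)(C)C)C1=O
A5 | alternative 3 | cis-fused 7,7a-dihydro oxa-Michael adduct (C7 epimers) | C=CC[C@]12C=C(OC)C(=O)C(OC)[C@H]1O[C@H](C)[C@H]2c1cc(OC)c(OC)c(OC)c1
A6 | alternative 3 | 4-allyl-4-[(1S,2R)-2-hydroxy-1-(3,4,5-trimethoxyphenyl)propyl]-2,6-dimethoxycyclohexa-2,5-dienone | C=CCC1(C=C(OC)C(=O)C(OC)=C1)[C@H](c1cc(OC)c(OC)c(OC)c1)[C@@H](C)O
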